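**Retrosynthetic overview**

- Feature: in ring B (the 2H-pyran ring) the atoms O1, C2 (the only stereocentre, S, carrying CH3 and the 4-hydroxy-4-methylpentyl chain), C3, C4 and C4a match, one by one, a phenol oxygen, the β- and α-carbons of a β-methyl enal and the carbonyl carbon of an aryl aldehyde. Ring A (hydroquinone ring) and ring C (4-hydroxyphenyl ring) are bought as arenes.
- 14 ⇒ 4-hydroxybenzaldehyde 13 + acetyl hydroquinone 12 (Claisen–Schmidt at the enone C=C) ⇒ dimethyl ether 10 (oxidative demethylation, reduction) ⇒ bromide 9 (Br–Li exchange, acetylation) ⇒ 3-formyl chromene 8 (decarbonylation).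
- 8 ⇒ salicylaldehyde 3 + (E)-7-hydroxycitral 7 by aminocatalytic oxa-Michael–aldol condensation, which forms O1–C2 and C3–C4, closes ring B (the only ring closed in the route) and sets C2.
- 3 ⇐ 2,5-dimethoxyphenol 1 (ortho-formylation, then bromination); 7 ⇐ geranyl acetate 4 (distal hydration with saponification, then MnO2).

Key step: step 5

Remark: C2 of the target is read from the SMILES as S (O1 > C3 > side-chain CH2 > CH3); geranyl acetate of high E purity is taken as the purchased terpene, and the formylation is placed before the bromination so that each has only one reactive position.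

**Step 1**
Reactants: 1 2,5-dimethoxyphenol
Product: 2 2-hydroxy-3,6-dimethoxybenzaldehyde
Conditions: MgCl2, Et3N, (CH2O)n, MeCN, reflux; aq. HCl work-up
Reagents that add atoms: paraformaldehyde (formaldehyde), C=O
Why: In the magnesium-mediated ortho-formylation (Casnati–Skattebøl) the magnesium phenoxide delivers formaldehyde to the only free ortho carbon and a second formaldehyde oxidises the benzylic alkoxide to the aldehyde.

**Step 2**
Reactants: 2 2-hydroxy-3,6-dimethoxybenzaldehyde
Product: 3 5-bromo-2-hydroxy-3,6-dimethoxybenzaldehyde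
Conditions: NBS (1.05 equiv), MeCN, 0 °C → rt
Reagents that add atoms: N-bromosuccinimide, O=C1CCC(=O)N1Br
Why: Electrophilic aromatic bromination should go to C5, which is para to the free phenol and ortho to a methoxy group, because the only other free carbon (C4) is meta to the phenol and para to the formyl group.

**Step 3**
Reactants: 4 geranyl acetate
Product: 6 (E)-3,7-dimethyloct-2-ene-1,7-diol, via hydroxy acetate 5 (not isolated)
Conditions: Hg(OAc)2, THF/H2O, rt; then NaBH4, 3 M NaOH, 0 °C; then MeOH, rt
Reagents that add atoms: water, O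
Why: Markovnikov oxymercuration–demercuration picks the electron-rich 6,7-alkene over the 2,3-alkene that the allylic acetate deactivates, and the alkaline medium then saponifies the acetate without touching the E-2,3-alkene.

**Step 4**
Reactants: 6 (E)-3,7-dimethyloct-2-ene-1,7-diol
Product: 7 (E)-7-hydroxy-3,7-dimethyloct-2-enal
Conditions: activated MnO2 (excess), CH2Cl2, rt; used fresh
Reagents that add atoms: none
Why: MnO2 oxidises only the allylic primary alcohol, leaves the tertiary alcohol alone and keeps the E geometry of the alkene.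

**Step 5**
Reactants: 3 5-bromo-2-hydroxy-3,6-dimethoxybenzaldehyde; 7 (E)-7-hydroxy-3,7-dimethyloct-2-enal (1.5 equiv)
Product: 8 (S)-6-bromo-2-(4-hydroxy-4-methylpentyl)-5,8-dimethoxy-2-methyl-2H-chromene-3-carbaldehyde
Conditions: (R)-2-[diphenyl(trimethylsilyloxy)methyl]pyrrolidine (20 mol%), 2-nitrobenzoic acid (20 mol%), 4 Å molecular sieves, toluene, 0 °C → rt, dark
Reagents that add atoms: none
Why: Proposed new method: the amine and enal 7 form an E-configured iminium ion, the single phenol oxygen of 3 adds to its β-carbon (O1–C2), and the enamine so formed attacks the neighbouring aryl aldehyde (C3–C4) before loss of water and hydrolysis free the catalyst and the conjugated 3-formyl chromene. The closest known reaction type is the diarylprolinol silyl ether-catalysed oxa-Michael–aldol condensation of salicylaldehydes with β-monosubstituted enals, together with iminium-ion conjugate additions of the same catalysts to β,β-disubstituted enals; joining the two at a β-methyl-β-alkyl enal to make a fully substituted C2 is the untested part. Ring B closes by a 6-exo-trig (enolexo) aldol addition that follows the intermolecular oxa-Michael step and is made irreversible by dehydration, which drains the reversible C–O bond formation. C2 is set by the catalyst: its C(Ph)2OSiMe3 group covers one face of the s-trans E-iminium ion, and on this shielding model the (R)-catalyst leaves open the Si face of the enal β-carbon, attack on which gives the S configuration. The step needs the E geometry of 7 to last until the C–O bond is made, so the acid co-catalyst, the low temperature and the excess of geometrically pure enal are chosen to keep dienamine-mediated E/Z scrambling and γ-carbon reactivity slower than conjugate addition. Chemoselectivity rests on the substrates: 3 has only one phenol, and the tertiary alcohol of 7 is a weak, hindered nucleophile whose own conjugate addition is reversible and leads to no stable product.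

**Step 6**
Reactants: 8 (S)-6-bromo-2-(4-hydroxy-4-methylpentyl)-5,8-dimethoxy-2-methyl-2H-chromene-3-carbaldehyde
Product: 9 (S)-5-(6-bromo-5,8-dimethoxy-2-methyl-2H-chromen-2-yl)-2-methylpentan-2-ol
Conditions: RhCl(PPh3)3 (1.1 equiv), degassed toluene, 90 °C, dark
Reagents that add atoms: none
Why: In the Tsuji–Wilkinson decarbonylation the formyl C–H bond adds to monovalent rhodium, carbon monoxide is extruded and C–H reductive elimination leaves hydrogen at C3 with RhCl(CO)(PPh3)2 as the stable end point, while the aryl bromide is inert to this complex and C2 is not involved as long as heat and light are limited.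

**Step 7**
Reactants: 9 (S)-5-(6-bromo-5,8-dimethoxy-2-methyl-2H-chromen-2-yl)-2-methylpentan-2-ol
Product: 10 (S)-1-[2-(4-hydroxy-4-methylpentyl)-5,8-dimethoxy-2-methyl-2H-chromen-6-yl]ethan-1-one
Conditions: t-BuLi (3.2 equiv), THF, −78 °C; then MeC(O)N(OMe)Me, −78 → 0 °C; sat. aq. NH4Cl
Reagents that add atoms: N-methoxy-N-methylacetamide, CC(=O)N(C)OC
Why: After the first equivalent of t-BuLi has deprotonated the tertiary alcohol, bromine–lithium exchange is the fastest process at −78 °C, and the aryllithium adds only once to the Weinreb amide because the chelated tetrahedral intermediate lasts until work-up.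

**Step 8**
Reactants: 10 (S)-1-[2-(4-hydroxy-4-methylpentyl)-5,8-dimethoxy-2-methyl-2H-chromen-6-yl]ethan-1-one
Product: 12 (S)-1-[5,8-dihydroxy-2-(4-hydroxy-4-methylpentyl)-2-methyl-2H-chromen-6-yl]ethan-1-one, via acetylquinone 11 (not isolated)
Conditions: (NH4)2Ce(NO3)6 (2.5 equiv), MeCN/H2O, 0 °C, short contact; extract into EtOAc, then shake with aq. Na2S2O4, 0 °C → rt
Reagents that add atoms: water, O (source of the two new ring oxygens; the methoxy groups leave as methanol)
Why: Oxidative demethylation of a para-dimethoxyarene by tetravalent cerium gives the para-quinone through ipso attack of water on the arene radical cation, and immediate dithionite reduction in the cold returns the hydroquinone before the electrophilic, pyran-fused acetylquinone can add nucleophiles or open at C2.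

**Step 9**
Reactants: 12 (S)-1-[5,8-dihydroxy-2-(4-hydroxy-4-methylpentyl)-2-methyl-2H-chromen-6-yl]ethan-1-one; 13 4-hydroxybenzaldehyde
Product: 14 (E)-1-[(2S)-5,8-dihydroxy-2-(4-hydroxy-4-methylpentyl)-2-methyl-2H-chromen-6-yl]-3-(4-hydroxyphenyl)prop-2-en-1-one
Conditions: KOH (50% aq.), EtOH, degassed, argon, rt; then cold 1 M HCl to pH 4–5
Reagents that add atoms: none
Why: In the Claisen–Schmidt condensation the methyl ketone enolate adds to the non-enolisable aldehyde and E1cB loss of hydroxide gives the conjugated enone in its thermodynamically preferred E geometry, with oxygen excluded because the hydroquinone dianion is air-sensitive and with C2 remote from the reacting centres.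

**Compound list**

1 | 2,5-dimethoxyphenol | COc1ccc(OC)c(O)c1 | starting material
2 | 2-hydroxy-3,6-dimethoxybenzaldehyde | O=Cc1c(O)c(OC)ccc1OC | intermediate
3 | 5-bromo-2-hydroxy-3,6-dimethoxybenzaldehyde | COc1cc(Br)c(OC)c(C=O)c1O | intermediate
4 | geranyl acetate, (E)-3,7-dimethylocta-2,6-dien-1-yl acetate | CC(C)=CCC/C(C)=C/COC(C)=O | starting material
5 | (E)-7-hydroxy-3,7-dimethyloct-2-en-1-yl acetate | CC(C)(O)CCC/C(C)=C/COC(C)=O | intermediate (not isolated)
6 | (E)-3,7-dimethyloct-2-ene-1,7-diol | CC(C)(O)CCC/C(C)=C/CO | intermediate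
7 | (E)-7-hydroxy-3,7-dimethyloct-2-enal | CC(C)(O)CCC/C(C)=C/C=O | intermediate
8 | (S)-6-bromo-2-(4-hydroxy-4-methylpentyl)-5,8-dimethoxy-2-methyl-2H-chromene-3-carbaldehyde | CC(C)(O)CCC[C@@]1(C)C(C=O)=Cc2c(OC)c(Br)cc(OC)c2O1 | intermediate
9 | (S)-5-(6-bromo-5,8-dimethoxy-2-methyl-2H-chromen-2-yl)-2-methylpentan-2-ol | CC(C)(O)CCC[C@@]1(C)C=Cc2c(OC)c(Br)cc(OC)c2O1 | intermediate
10 | (S)-1-[2-(4-hydroxy-4-methylpentyl)-5,8-dimethoxy-2-methyl-2H-chromen-6-yl]ethan-1-one | CC(C)(O)CCC[C@@]1(C)C=Cc2c(OC)c(C(C)=O)cc(OC)c2O1 | intermediate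
11 | (S)-6-acetyl-2-(4-hydroxy-4-methylpentyl)-2-methyl-2H-chromene-5,8-dione | CC(C)(O)CCC[C@@]1(C)C=CC2=C(O1)C(=O)C=C(C(C)=O)C2=O | intermediate (not isolated)
12 | (S)-1-[5,8-dihydroxy-2-(4-hydroxy-4-methylpentyl)-2-methyl-2H-chromen-6-yl]ethan-1-one | CC(C)(O)CCC[C@@]1(C)C=Cc2c(O)c(C(C)=O)cc(O)c2O1 | intermediate
13 | 4-hydroxybenzaldehyde | O=Cc1ccc(O)cc1 | starting material
14 | (E)-1-[(2S)-5,8-dihydroxy-2-(4-hydroxy-4-methylpentyl)-2-methyl-2H-chromen-6-yl]-3-(4-hydroxyphenyl)prop-2-en-1-one | CC(C)(O)CCC[C@@]1(C)C=Cc2c(O)c(C(=O)/C=C/c3ccc(O)cc3)cc(O)c2O1 | target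

**Step count and risks**

Total steps: 9. Longest linear sequence: 7 (steps 1, 2, 5, 6, 7, 8, 9; the enal branch through steps 3 and 4 is equally long).

Steps most likely to fail:

1. Step 5 (Proposed new method). What may go wrong: E/Z scrambling of the enal through its dienamine and reaction at the γ-carbon may outrun oxygen conjugate addition. Facial selectivity may also be poor at a β-carbon whose two substituents are similar in size. The aldol closure onto an aldehyde flanked by OH and OMe may be slow. The result would be low enantiomeric purity or the wrong connectivity. Fallback: it sets out from 1 and 7 and returns at 9, so that step 6 is also bypassed. Phenol 1 would be brominated para to the hydroxyl group (NBS, MeCN, 0 °C) to 4-bromo-2,5-dimethoxyphenol F1. F1 and enal 7 would be heated with PhB(OH)2 and AcOH in toluene with removal of water. This is the known boronate-templated phenol–enal condensation, which runs through an ortho-quinone methide and oxa-6π electrocyclisation, and it should give racemic 5-(6-bromo-5,8-dimethoxy-2-methyl-2H-chromen-2-yl)-2-methylpentan-2-ol F2. Preparative HPLC on a chiral stationary phase would then separate the S enantiomer, which is 9, from (R)-5-(6-bromo-5,8-dimethoxy-2-methyl-2H-chromen-2-yl)-2-methylpentan-2-ol F3, which is set aside. The route resumes at step 7.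

2. Step 9. What may go wrong: the hydroquinone dianion may be oxidised by traces of air under strong base, and addition to the aldehyde may be sluggish because its phenoxide form is deactivated. Fallback: it sets out from 12 and 13 and returns at 14. Aldehyde 13 would be converted into 4-(methoxymethoxy)benzaldehyde F10 (MOMCl, i-Pr2NEt, CH2Cl2). Ketone 12 would be protected selectively at the non-chelated 8-OH under the same mild conditions at 0 °C to give (S)-1-[5-hydroxy-2-(4-hydroxy-4-methylpentyl)-8-(methoxymethoxy)-2-methyl-2H-chromen-6-yl]ethan-1-one F11, with the hydrogen-bonded 5-OH and the tertiary alcohol left free. An ordinary Claisen–Schmidt condensation of F11 with F10 (KOH, EtOH, rt) no longer involves a hydroquinone dianion and should give (E)-1-[(2S)-5-hydroxy-2-(4-hydroxy-4-methylpentyl)-8-(methoxymethoxy)-2-methyl-2H-chromen-6-yl]-3-[4-(methoxymethoxy)phenyl]prop-2-en-1-one F12. Both acetals would then be removed with dilute HCl in MeOH at rt to give 14.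

3. Step 6. What may go wrong: carbon monoxide extrusion at the hindered, fully substituted C3 may be slow and need temperatures at which the chromene opens and recloses electrocyclically, eroding the configuration at C2; rhodium may also insert into the C–Br bond. Fallback: it sets out from 8 and returns at 9, with no step above 80 °C.
   - Pinnick oxidation (NaClO2, NaH2PO4, 2-methylbut-2-ene, t-BuOH/H2O) would give (S)-6-bromo-2-(4-hydroxy-4-methylpentyl)-5,8-dimethoxy-2-methyl-2H-chromene-3-carboxylic acid F4.
   - Diphenylphosphoryl azide and Et3N in toluene would convert F4 into (S)-6-bromo-2-(4-hydroxy-4-methylpentyl)-5,8-dimethoxy-2-methyl-2H-chromene-3-carbonyl azide F5. At 80 °C F5 should undergo Curtius rearrangement to (S)-5-(6-bromo-3-isocyanato-5,8-dimethoxy-2-methyl-2H-chromen-2-yl)-2-methylpentan-2-ol F6.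
   - Hydrolysis with dilute aqueous HCl in THF would give (S)-6-bromo-2-(4-hydroxy-4-methylpentyl)-5,8-dimethoxy-2-methylchroman-3-one F7.
   - NaBH4 in MeOH would reduce F7 to (2S)-6-bromo-2-(4-hydroxy-4-methylpentyl)-5,8-dimethoxy-2-methylchroman-3-ol F8, whose C3 configuration is immaterial.
   - MsCl and Et3N should sulfonylate only the secondary alcohol, giving (2S)-6-bromo-2-(4-hydroxy-4-methylpentyl)-5,8-dimethoxy-2-methylchroman-3-yl methanesulfonate F9. DBU in toluene at 80 °C would then eliminate toward C4, the only direction open because C2 carries no hydrogen, to give 9.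

**Further compounds**

F1 | step 5 | 4-bromo-2,5-dimethoxyphenol | COc1cc(Br)c(OC)cc1O
F2 | step 5 | racemic 5-(6-bromo-5,8-dimethoxy-2-methyl-2H-chromen-2-yl)-2-methylpentan-2-ol | CC(C)(O)CCCC1(C)C=Cc2c(OC)c(Br)cc(OC)c2O1
F3 | step 5 | (R)-5-(6-bromo-5,8-dimethoxy-2-methyl-2H-chromen-2-yl)-2-methylpentan-2-ol | CC(C)(O)CCC[C@]1(C)C=Cc2c(OC)c(Br)cc(OC)c2O1
F4 | step 6 | (S)-6-bromo-2-(4-hydroxy-4-methylpentyl)-5,8-dimethoxy-2-methyl-2H-chromene-3-carboxylic acid | CC(C)(O)CCC[C@@]1(C)C(C(=O)O)=Cc2c(OC)c(Br)cc(OC)c2O1
F5 | step 6 | (S)-6-bromo-2-(4-hydroxy-4-methylpentyl)-5,8-dimethoxy-2-methyl-2H-chromene-3-carbonyl azide | CC(C)(O)CCC[C@@]1(C)C(C(=O)N=[N+]=[N-])=Cc2c(OC)c(Br)cc(OC)c2O1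
F6 | step 6 | (S)-5-(6-bromo-3-isocyanato-5,8-dimethoxy-2-methyl-2H-chromen-2-yl)-2-methylpentan-2-ol | CC(C)(O)CCC[C@@]1(C)C(N=C=O)=Cc2c(OC)c(Br)cc(OC)c2O1
F7 | step 6 | (S)-6-bromo-2-(4-hydroxy-4-methylpentyl)-5,8-dimethoxy-2-methylchroman-3-one | CC(C)(O)CCC[C@@]1(C)C(=O)Cc2c(OC)c(Br)cc(OC)c2O1
F8 | step 6 | (2S)-6-bromo-2-(4-hydroxy-4-methylpentyl)-5,8-dimethoxy-2-methylchroman-3-ol, C3 epimers | CC(C)(O)CCC[C@@]1(C)C(O)Cc2c(OC)c(Br)cc(OC)c2O1
F9 | step 6 | (2S)-6-bromo-2-(4-hydroxy-4-methylpentyl)-5,8-dimethoxy-2-methylchroman-3-yl methanesulfonate, C3 epimers | CC(C)(O)CCC[C@@]1(C)C(OS(C)(=O)=O)Cc2c(OC)c(Br)cc(OC)c2O1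
F10 | step 9 | 4-(methoxymethoxy)benzaldehyde | COCOc1ccc(C=O)cc1
F11 | step 9 | (S)-1-[5-hydroxy-2-(4-hydroxy-4-methylpentyl)-8-(methoxymethoxy)-2-methyl-2H-chromen-6-yl]ethan-1-one | CC(C)(O)CCC[C@@]1(C)C=Cc2c(O)c(C(C)=O)cc(OCOC)c2O1
F12 | step 9 | (E)-1-[(2S)-5-hydroxy-2-(4-hydroxy-4-methylpentyl)-8-(methoxymethoxy)-2-methyl-2H-chromen-6-yl]-3-[4-(methoxymethoxy)phenyl]prop-2-en-1-one | CC(C)(O)CCC[C@@]1(C)C=Cc2c(O)c(C(=O)/C=C/c3ccc(OCOC)cc3)cc(OCOC)c2O1
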